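**Retrosynthetic overview**

- The target is reached by removing six silyl ethers from its hexasilyl ether. The resorcinol oxygens carry triisopropylsilyl groups so that the ortho oxygen stays inert toward a neighbouring enolate and toward the carbene; the two 4-hydroxyphenyl units carry tert-butyldimethylsilyl groups.
- The feature used is the tetrahydrofuran ring O1–C2–C3–C4–C5: the benzylic carbon C2 on O1 and the ketone α-carbon C3 are 1,5-related across C4–C5–O1. The C2–C3 bond is therefore made by insertion of a rhodium carbene at C3 into a benzylic C–H bond of an O1–CH2–aryl ether. This closes the only ring formed in the route and sets C2 and C3.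
- The diazo ketone comes from the 4-silyloxybenzyl ether of an anti aldol by trifluoroacetylation and diazo transfer at the methylene ketone (the future C3).
- The anti aldol (C4 and C5) comes from the mono enol silane of a symmetrical 1,4-diaryl-1,4-diketone and 4-silyloxybenzaldehyde by a catalytic enantioselective Mukaiyama aldol addition.
- The diketone comes from the zinc-mediated condensation of silylated 2',4'-dihydroxyacetophenone with its own α-bromo derivative. Tetrahydrofuran numbering (O1, C2–C5) is used for these atoms at every stage.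

Key step: step 11

Assumption: the (R,R)-bisphosphoramide (two (R)-N,N'-dimethyl-1,1'-binaphthyl-2,2'-diamine phosphoramide units joined by a pentane-1,5-diyl chain) is taken to direct the nucleophile to the Re face of aromatic aldehydes, so its (S,S)-antipode is used for the Si-face addition needed here.

**Step 1**
Reactants: 1 2',4'-dihydroxyacetophenone
Product: 2 1-[2,4-bis(triisopropylsilyloxy)phenyl]ethanone
Conditions: TIPSCl (2.4 equiv), imidazole (5 equiv), DMAP (cat.), DMF, 40 °C
Reagents that add atoms: triisopropylsilyl chloride, CC(C)[Si](Cl)(C(C)C)C(C)C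
Why: Imidazole-mediated O-silylation of both phenols (the chelated ortho hydroxyl needs DMAP and gentle warming) gives bulky silyl ethers that should neither pass silicon to a neighbouring enolate nor engage the later carbene.

**Step 2**
Reactants: 2 1-[2,4-bis(triisopropylsilyloxy)phenyl]ethanone
Product: 4 2-bromo-1-[2,4-bis(triisopropylsilyloxy)phenyl]ethanone, via trimethylsilyl enol ether 3 (not isolated)
Conditions: LiN(SiMe3)2 (1.1 equiv), THF, −78 °C; Me3SiCl (1.2 equiv); then N-bromosuccinimide (1.05 equiv), −78 → 0 °C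
Reagents that add atoms: N-bromosuccinimide, O=C1CCC(=O)N1Br
Why: In this α-bromination of a ketone through its silyl enol ether, the enol silane is far more nucleophilic than the acyl-deactivated arene, so N-bromosuccinimide should brominate only the α-carbon, under acid-free conditions that leave the aryl silyl ethers intact.

**Step 3**
Reactants: 2 1-[2,4-bis(triisopropylsilyloxy)phenyl]ethanone; 4 2-bromo-1-[2,4-bis(triisopropylsilyloxy)phenyl]ethanone
Product: 6 1,4-bis[2,4-bis(triisopropylsilyloxy)phenyl]butane-1,4-dione, via 2-aroyl-1-arylcyclopropanol 5 (not isolated)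
Conditions: 2 (1.5 equiv), 4 (1 equiv), ZnCl2 (2 equiv), Et2NH (1.5 equiv), t-BuOH (1.5 equiv), toluene, rt
Reagents that add atoms: none
Why: In this zinc-mediated condensation of a methyl ketone with an α-bromomethyl ketone, the zinc enolate of 2 adds to the carbonyl group of 4, 1,3-dehydrobromination of the bromo aldolate gives the zinc 2-acylcyclopropanolate, and its ring opening toward the ketone-stabilised carbanion delivers the 1,4-diaryl-1,4-diketone without strong base.

**Step 4**
Reactants: 6 1,4-bis[2,4-bis(triisopropylsilyloxy)phenyl]butane-1,4-dione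
Product: 8 (Z)-4-(tert-butyldimethylsilyloxy)-1,4-bis[2,4-bis(triisopropylsilyloxy)phenyl]but-3-en-1-one, via lithium mono-enolate 7 (not isolated)
Conditions: LiN(SiMe3)2 (1.0 equiv), THF, −78 °C; then TBSOTf (1.05 equiv), −78 °C; chromatography on Et3N-washed silica
Reagents that add atoms: tert-butyldimethylsilyl triflate, CC(C)(C)[Si](C)(C)OS(=O)(=O)C(F)(F)F
Why: Kinetic deprotonation of one of the two equivalent methylene ketones gives the (Z)-lithium enolate usual for aryl ketones, and the mono-anion resists a second deprotonation, so O-silylation should give mainly the mono enol silane; bis-silylated material and unchanged 6 are separated and recycled.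

**Step 5**
Reactants: 8 (Z)-4-(tert-butyldimethylsilyloxy)-1,4-bis[2,4-bis(triisopropylsilyloxy)phenyl]but-3-en-1-one; 9 4-(tert-butyldimethylsilyloxy)benzaldehyde
Product: 11 (2R)-1,4-bis[2,4-bis(triisopropylsilyloxy)phenyl]-2-{(S)-[4-(tert-butyldimethylsilyloxy)phenyl](hydroxy)methyl}butane-1,4-dione, via trichlorosilyl aldolate 10 (not isolated)
Conditions: SiCl4 (1.5 equiv), (S,S)-bisphosphoramide (5 mol%), iPr2NEt (10 mol%), CH2Cl2, −78 °C; then sat. aq. NaHCO3
Reagents that add atoms: none
Why: In this Lewis-base-catalysed, SiCl4-mediated Mukaiyama aldol addition the phosphoramide-bound trichlorosilyl cation activates the aldehyde and the enol silane adds through an open antiperiplanar transition state in which the α-substituent avoids the silicon-bound aldehyde, which should give the anti adduct, while the (S,S) catalyst exposes the Si face of the aldehyde and so sets C5 as S and C4 as R.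

**Step 6**
Reactants: 9 4-(tert-butyldimethylsilyloxy)benzaldehyde
Product: 12 [4-(tert-butyldimethylsilyloxy)phenyl]methanol
Conditions: NaBH4, MeOH, 0 °C
Reagents that add atoms: none
Why: Hydride reduction of the aldehyde is chemoselective, and the aryl silyl ether is untouched at 0 °C.

**Step 7**
Reactants: 12 [4-(tert-butyldimethylsilyloxy)phenyl]methanol
Product: 13 4-(tert-butyldimethylsilyloxy)benzyl 2,2,2-trichloroacetimidate
Conditions: Cl3CCN (1.5 equiv), DBU (1,8-diazabicyclo[5.4.0]undec-7-ene, 10 mol%), CH2Cl2, 0 °C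
Reagents that add atoms: trichloroacetonitrile, N#CC(Cl)(Cl)Cl
Why: Base-catalysed addition of the alcohol to the nitrile gives the trichloroacetimidate.

**Step 8**
Reactants: 11 (2R)-1,4-bis[2,4-bis(triisopropylsilyloxy)phenyl]-2-{(S)-[4-(tert-butyldimethylsilyloxy)phenyl](hydroxy)methyl}butane-1,4-dione; 13 4-(tert-butyldimethylsilyloxy)benzyl 2,2,2-trichloroacetimidate
Product: 14 (2R)-1,4-bis[2,4-bis(triisopropylsilyloxy)phenyl]-2-{(S)-[4-(tert-butyldimethylsilyloxy)benzyloxy][4-(tert-butyldimethylsilyloxy)phenyl]methyl}butane-1,4-dione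
Conditions: 13 (2 equiv), La(OTf)3 (5 mol%), toluene, 0 °C → rt
Reagents that add atoms: none
Why: In this acid-catalysed benzyl transfer the mild Lewis acid ionises the electron-rich imidate to the 4-silyloxybenzyl cation, which the secondary hydroxyl captures without base, so retro-aldol cleavage and epimerisation at C4 are avoided and C5 keeps its configuration because its C–O bond is not broken.

**Step 9**
Reactants: 14 (2R)-1,4-bis[2,4-bis(triisopropylsilyloxy)phenyl]-2-{(S)-[4-(tert-butyldimethylsilyloxy)benzyloxy][4-(tert-butyldimethylsilyloxy)phenyl]methyl}butane-1,4-dione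
Product: 16 (3R)-1,4-bis[2,4-bis(triisopropylsilyloxy)phenyl]-3-{(S)-[4-(tert-butyldimethylsilyloxy)benzyloxy][4-(tert-butyldimethylsilyloxy)phenyl]methyl}-2-(trifluoroacetyl)butane-1,4-dione, via lithium enolate 15 (not isolated)
Conditions: LiN(SiMe3)2 (1.1 equiv), THF, −78 °C; then CF3CO2CH2CF3 (1.3 equiv), −78 °C; cold 1 M aq. HCl; crude 16 used directly
Reagents that add atoms: 2,2,2-trifluoroethyl trifluoroacetate, O=C(OCC(F)(F)F)C(F)(F)F
Why: Kinetic enolisation should occur at the unhindered CH2 (C3) and not at the tertiary C4–H, so Claisen-type C-trifluoroacetylation activates C3 for diazo transfer without β-elimination of the benzyloxy group, the product being carried on as its mixture of C3 epimers and enol form.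

**Step 10**
Reactants: 16 (3R)-1,4-bis[2,4-bis(triisopropylsilyloxy)phenyl]-3-{(S)-[4-(tert-butyldimethylsilyloxy)benzyloxy][4-(tert-butyldimethylsilyloxy)phenyl]methyl}-2-(trifluoroacetyl)butane-1,4-dione
Product: 17 (3R)-2-diazo-1,4-bis[2,4-bis(triisopropylsilyloxy)phenyl]-3-{(S)-[4-(tert-butyldimethylsilyloxy)benzyloxy][4-(tert-butyldimethylsilyloxy)phenyl]methyl}butane-1,4-dione
Conditions: 4-acetamidobenzenesulfonyl azide (1.5 equiv), Et3N (1.5 equiv), H2O (1 equiv), MeCN, rt
Reagents that add atoms: 4-acetamidobenzenesulfonyl azide, CC(=O)Nc1ccc(cc1)S(=O)(=O)N=[N+]=[N-]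
Why: In this detrifluoroacetylative (Regitz-type) diazo transfer the ammonium enolate of the 1,3-diketone adds to the sulfonyl azide and the adduct collapses with transfer of the trifluoroacetyl group to the sulfonamide nitrogen, under conditions too mild to enolise C4.

**Step 11**
Reactants: 17 (3R)-2-diazo-1,4-bis[2,4-bis(triisopropylsilyloxy)phenyl]-3-{(S)-[4-(tert-butyldimethylsilyloxy)benzyloxy][4-(tert-butyldimethylsilyloxy)phenyl]methyl}butane-1,4-dione
Product: 18 [(2S,3R,4R,5S)-2,5-bis[4-(tert-butyldimethylsilyloxy)phenyl]tetrahydrofuran-3,4-diyl]bis{[2,4-bis(triisopropylsilyloxy)phenyl]methanone}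
Conditions: Rh2(PTTL)4 (dirhodium tetrakis[N-phthaloyl-tert-leucinate], 2 mol%, matched antipode), toluene, 17 added slowly, −60 → −20 °C
Reagents that add atoms: none
Why: The dirhodium carboxylate expels N2 from 17 to give an electrophilic rhodium carbene at C3, which inserts into one benzylic C–H bond of the O1–CH2–aryl group through a concerted three-centre transition state with hydride-transfer character, so that the C2–C3 and C3–H bonds form together with retention at C2. The closest known reaction type is the dirhodium-carboxylate-catalysed intramolecular 1,5 C–H insertion of α-alkyl α-diazo carbonyl compounds into benzylic or ether C–H bonds, which gives cis-2-aryl five-membered rings at low temperature with this phthalimido carboxylate. The tetrahydrofuran closes by 1,5 insertion, C3 joining C2 across C4–C5–O1 in a five-membered transition state. C3 (R) is controlled by allylic-type strain in the carbene, whose aroyl group eclipses H–C4 so that C2 arrives on the face anti to the C4 aroyl group (3,4-trans); C2 (S) is controlled by the carboxylate wall, the hydrogen being transferred that leaves the aryl group pointing away from the ligands, cis to the C3 aroyl group and trans to the C5 aryl group. The step needs insertion to outrun 1,2-hydride migration from C4 and capture of the carbene by oxygen lone pairs: the C2–H bond is doubly activated (ether oxygen and para-silyloxyaryl), H–C4 is α to a ketone and a poor hydride donor, the bulky carboxylate and low temperature disfavour migration, and the ortho oxygens are shielded by triisopropylsilyl groups. The catalyst antipode taken is the one that reinforces this substrate bias from C4 and C5.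

**Step 12**
Reactants: 18 [(2S,3R,4R,5S)-2,5-bis[4-(tert-butyldimethylsilyloxy)phenyl]tetrahydrofuran-3,4-diyl]bis{[2,4-bis(triisopropylsilyloxy)phenyl]methanone}
Product: 19 [(2S,3R,4R,5S)-2,5-bis(4-hydroxyphenyl)tetrahydrofuran-3,4-diyl]bis[(2,4-dihydroxyphenyl)methanone] (CNP0237262.3)
Conditions: HF·pyridine (excess), pyridine, THF, 0 °C → rt
Reagents that add atoms: none
Why: Fluoride cleaves all six aryl O–Si bonds under buffered, weakly acidic conditions that should neither enolise C3/C4 nor open the β-alkoxy ketone by retro-oxa-Michael reaction, so the four stereocentres are kept.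

**Compound list**

1 | 2',4'-dihydroxyacetophenone | CC(=O)c1ccc(O)cc1O | starting material
2 | 1-[2,4-bis(triisopropylsilyloxy)phenyl]ethanone | CC(=O)c1ccc(O[Si](C(C)C)(C(C)C)C(C)C)cc1O[Si](C(C)C)(C(C)C)C(C)C | intermediate
3 | trimethylsilyl enol ether of 2, 1-[2,4-bis(triisopropylsilyloxy)phenyl]-1-(trimethylsilyloxy)ethene | C=C(O[Si](C)(C)C)c1ccc(O[Si](C(C)C)(C(C)C)C(C)C)cc1O[Si](C(C)C)(C(C)C)C(C)C | intermediate
4 | 2-bromo-1-[2,4-bis(triisopropylsilyloxy)phenyl]ethanone | O=C(CBr)c1ccc(O[Si](C(C)C)(C(C)C)C(C)C)cc1O[Si](C(C)C)(C(C)C)C(C)C | intermediate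
5 | {2-[2,4-bis(triisopropylsilyloxy)phenyl]-2-hydroxycyclopropyl}[2,4-bis(triisopropylsilyloxy)phenyl]methanone (present as its zinc alkoxide; relative configuration not defined) | OC1(CC1C(=O)c1ccc(O[Si](C(C)C)(C(C)C)C(C)C)cc1O[Si](C(C)C)(C(C)C)C(C)C)c1ccc(O[Si](C(C)C)(C(C)C)C(C)C)cc1O[Si](C(C)C)(C(C)C)C(C)C | intermediate
6 | 1,4-bis[2,4-bis(triisopropylsilyloxy)phenyl]butane-1,4-dione | O=C(CCC(=O)c1ccc(O[Si](C(C)C)(C(C)C)C(C)C)cc1O[Si](C(C)C)(C(C)C)C(C)C)c1ccc(O[Si](C(C)C)(C(C)C)C(C)C)cc1O[Si](C(C)C)(C(C)C)C(C)C | intermediate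
7 | lithium (Z)-mono-enolate of 6 | [Li]O/C(=C\CC(=O)c1ccc(O[Si](C(C)C)(C(C)C)C(C)C)cc1O[Si](C(C)C)(C(C)C)C(C)C)c1ccc(O[Si](C(C)C)(C(C)C)C(C)C)cc1O[Si](C(C)C)(C(C)C)C(C)C | intermediate
8 | (Z)-4-(tert-butyldimethylsilyloxy)-1,4-bis[2,4-bis(triisopropylsilyloxy)phenyl]but-3-en-1-one | CC(C)(C)[Si](C)(C)O/C(=C\CC(=O)c1ccc(O[Si](C(C)C)(C(C)C)C(C)C)cc1O[Si](C(C)C)(C(C)C)C(C)C)c1ccc(O[Si](C(C)C)(C(C)C)C(C)C)cc1O[Si](C(C)C)(C(C)C)C(C)C | intermediate
9 | 4-(tert-butyldimethylsilyloxy)benzaldehyde | O=Cc1ccc(O[Si](C)(C)C(C)(C)C)cc1 | starting material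
10 | O-trichlorosilyl ether of 11 | O=C(c1ccc(O[Si](C(C)C)(C(C)C)C(C)C)cc1O[Si](C(C)C)(C(C)C)C(C)C)C[C@@H](C(=O)c1ccc(O[Si](C(C)C)(C(C)C)C(C)C)cc1O[Si](C(C)C)(C(C)C)C(C)C)[C@@H](c1ccc(O[Si](C)(C)C(C)(C)C)cc1)O[Si](Cl)(Cl)Cl | intermediate
11 | (2R)-1,4-bis[2,4-bis(triisopropylsilyloxy)phenyl]-2-{(S)-[4-(tert-butyldimethylsilyloxy)phenyl](hydroxy)methyl}butane-1,4-dione (anti aldol) | O=C(c1ccc(O[Si](C(C)C)(C(C)C)C(C)C)cc1O[Si](C(C)C)(C(C)C)C(C)C)C[C@@H](C(=O)c1ccc(O[Si](C(C)C)(C(C)C)C(C)C)cc1O[Si](C(C)C)(C(C)C)C(C)C)[C@@H](c1ccc(O[Si](C)(C)C(C)(C)C)cc1)O | intermediate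
12 | [4-(tert-butyldimethylsilyloxy)phenyl]methanol | OCc1ccc(O[Si](C)(C)C(C)(C)C)cc1 | intermediate
13 | 4-(tert-butyldimethylsilyloxy)benzyl 2,2,2-trichloroacetimidate | N=C(OCc1ccc(O[Si](C)(C)C(C)(C)C)cc1)C(Cl)(Cl)Cl | intermediate
14 | (2R)-1,4-bis[2,4-bis(triisopropylsilyloxy)phenyl]-2-{(S)-[4-(tert-butyldimethylsilyloxy)benzyloxy][4-(tert-butyldimethylsilyloxy)phenyl]methyl}butane-1,4-dione | O=C(c1ccc(O[Si](C(C)C)(C(C)C)C(C)C)cc1O[Si](C(C)C)(C(C)C)C(C)C)C[C@@H](C(=O)c1ccc(O[Si](C(C)C)(C(C)C)C(C)C)cc1O[Si](C(C)C)(C(C)C)C(C)C)[C@@H](c1ccc(O[Si](C)(C)C(C)(C)C)cc1)OCc1ccc(O[Si](C)(C)C(C)(C)C)cc1 | intermediate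
15 | lithium (Z)-enolate of 14 at the methylene ketone | [Li]O/C(=C\[C@@H](C(=O)c1ccc(O[Si](C(C)C)(C(C)C)C(C)C)cc1O[Si](C(C)C)(C(C)C)C(C)C)[C@@H](c1ccc(O[Si](C)(C)C(C)(C)C)cc1)OCc1ccc(O[Si](C)(C)C(C)(C)C)cc1)c1ccc(O[Si](C(C)C)(C(C)C)C(C)C)cc1O[Si](C(C)C)(C(C)C)C(C)C | intermediate
16 | (3R)-1,4-bis[2,4-bis(triisopropylsilyloxy)phenyl]-3-{(S)-[4-(tert-butyldimethylsilyloxy)benzyloxy][4-(tert-butyldimethylsilyloxy)phenyl]methyl}-2-(trifluoroacetyl)butane-1,4-dione (mixture of epimers at the trifluoroacetyl-bearing carbon and enol form) | O=C(c1ccc(O[Si](C(C)C)(C(C)C)C(C)C)cc1O[Si](C(C)C)(C(C)C)C(C)C)C(C(=O)C(F)(F)F)[C@@H](C(=O)c1ccc(O[Si](C(C)C)(C(C)C)C(C)C)cc1O[Si](C(C)C)(C(C)C)C(C)C)[C@@H](c1ccc(O[Si](C)(C)C(C)(C)C)cc1)OCc1ccc(O[Si](C)(C)C(C)(C)C)cc1 | intermediate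
17 | (3R)-2-diazo-1,4-bis[2,4-bis(triisopropylsilyloxy)phenyl]-3-{(S)-[4-(tert-butyldimethylsilyloxy)benzyloxy][4-(tert-butyldimethylsilyloxy)phenyl]methyl}butane-1,4-dione | O=C(c1ccc(O[Si](C(C)C)(C(C)C)C(C)C)cc1O[Si](C(C)C)(C(C)C)C(C)C)C(=[N+]=[N-])[C@@H](C(=O)c1ccc(O[Si](C(C)C)(C(C)C)C(C)C)cc1O[Si](C(C)C)(C(C)C)C(C)C)[C@@H](c1ccc(O[Si](C)(C)C(C)(C)C)cc1)OCc1ccc(O[Si](C)(C)C(C)(C)C)cc1 | intermediate
18 | [(2S,3R,4R,5S)-2,5-bis[4-(tert-butyldimethylsilyloxy)phenyl]tetrahydrofuran-3,4-diyl]bis{[2,4-bis(triisopropylsilyloxy)phenyl]methanone} | O=C(c1ccc(O[Si](C(C)C)(C(C)C)C(C)C)cc1O[Si](C(C)C)(C(C)C)C(C)C)[C@@H]1[C@@H](C(=O)c2ccc(O[Si](C(C)C)(C(C)C)C(C)C)cc2O[Si](C(C)C)(C(C)C)C(C)C)[C@@H](c2ccc(O[Si](C)(C)C(C)(C)C)cc2)O[C@@H]1c1ccc(O[Si](C)(C)C(C)(C)C)cc1 | intermediate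
19 | [(2S,3R,4R,5S)-2,5-bis(4-hydroxyphenyl)tetrahydrofuran-3,4-diyl]bis[(2,4-dihydroxyphenyl)methanone] | O=C(c1ccc(O)cc1O)[C@@H]1[C@@H](C(=O)c2ccc(O)cc2O)[C@@H](c2ccc(O)cc2)O[C@@H]1c1ccc(O)cc1 | target

**Step count**

Total steps: 12. Longest linear sequence: 10 steps (steps 1, 2, 3, 4, 5, 8, 9, 10, 11, 12, from 2',4'-dihydroxyacetophenone).

**Steps most likely to fail**

Step 11 (key step). The carbene may be lost by migration of H–C4 to the carbene carbon (alkene formation), by capture through a silyloxy oxygen or an arene, or by hydrogen transfer on the wrong face or from the wrong benzylic hydrogen when the catalyst adds too little to the C4/C5 bias.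

Step 5. The α-branched (Z)-enol silane may add with poor anti/syn or poor facial discrimination, turnover may be slow, and the γ-hydroxy ketone may close to a cyclic hemiketal during work-up. The fallback replaces catalyst control by a diastereoselective boron aldol followed by resolution. It sets out from 6: Cy2BCl and Et3N (Et2O, 0 °C) would give the (E)-enol dicyclohexylborinate F1, whose closed chair transition state with 9 (−78 °C) should give the anti aldol as a racemate, that is 11 together with the (2S,1'R)-enantiomer F2. Preparative chromatography on a chiral stationary phase would remove F2 and return 11 to the route.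

Step 8. Acid may ionise the benzylic carbinol, cyclodehydrate the γ-hydroxy ketone to a dihydrofuran, or rearrange the imidate to the N-benzyl amide before transfer. The fallback is a neutral, silver-promoted alkylation. It sets out from 12: PPh3 and CBr4 (CH2Cl2, 0 °C, Appel reaction) would give 4-(tert-butyldimethylsilyloxy)benzyl bromide F3. F3 and 11 with Ag2O (4 Å molecular sieves, CH2Cl2, dark, rt) would give 14, where the route is rejoined.

**Further compounds**

F1 | step 5 | (E)-enol dicyclohexylborinate of 6 | C1CCCCC1B(C1CCCCC1)O/C(=C/CC(=O)c1ccc(O[Si](C(C)C)(C(C)C)C(C)C)cc1O[Si](C(C)C)(C(C)C)C(C)C)c1ccc(O[Si](C(C)C)(C(C)C)C(C)C)cc1O[Si](C(C)C)(C(C)C)C(C)C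
F2 | step 5 | (2S)-1,4-bis[2,4-bis(triisopropylsilyloxy)phenyl]-2-{(R)-[4-(tert-butyldimethylsilyloxy)phenyl](hydroxy)methyl}butane-1,4-dione (enantiomer of 11) | O=C(c1ccc(O[Si](C(C)C)(C(C)C)C(C)C)cc1O[Si](C(C)C)(C(C)C)C(C)C)C[C@H](C(=O)c1ccc(O[Si](C(C)C)(C(C)C)C(C)C)cc1O[Si](C(C)C)(C(C)C)C(C)C)[C@H](c1ccc(O[Si](C)(C)C(C)(C)C)cc1)O
F3 | step 8 | 4-(tert-butyldimethylsilyloxy)benzyl bromide | BrCc1ccc(O[Si](C)(C)C(C)(C)C)cc1
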